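## Structural features

The target (C22H26O7) is a depside. Two benzene rings share no carbon–carbon bond and are joined only by an aryl ester: ring A is a 2,4-dihydroxy-6-methylbenzoyl (orsellinoyl) group, ring B is 2-heptyl-4,6-dihydroxybenzoic acid (numbered from the carboxyl-bearing carbon C1), and the ester runs from the ring A carbonyl to the oxygen on C4 of ring B. There is no stereocentre and no stereogenic double bond, so no configuration has to be set or protected. The fragile groups are the depside ester, which hydroxide or alkoxide cleaves, the free β-resorcylic acid of ring B, which decarboxylates when heated or in strong acid, and three electron-rich phenols. The difficulty is regiochemical, not skeletal. Ring B carries four different substituents in a fixed 1,2,4,6 pattern, only one of its two hydroxyls may be acylated, the acyl partner is a benzoic acid with two ortho substituents, and the carboxyl must be freed at the end without a hydrolytic step. Ring B has oxygen on alternate carbons (the C1 carboxyl carbon, O on C4, O on C6) and an alkyl chain on C2, which is the pattern of an octanoyl-primed tetraketide folded between C1 and C2. The key step uses this pattern. The C1–C2 bond is formed by an intramolecular aldol condensation of a fourteen-carbon 3,5,7-trioxo acid chain whose carboxyl end and future C6 oxygen are held in one 1,3-dioxin-4-one, so ring B appears with the C4 hydroxyl as its only free one.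

## Logic of the disconnections

17 to 16. The three O–H groups that must appear last (the C1 carboxyl of ring B and the two phenols of ring A) are traced back to three O–benzyl bonds in 16. The cut is made there because hydrogenolysis is the one deprotection that cannot touch the aryl ester between the rings. The gain is that every acidic group is masked by one kind of group and all are removed together. The forward step must run at room temperature in a non-nucleophilic solvent so that 17 neither decarboxylates nor transesterifies.

16 to 11 and 15. The C(=O)–O bond between the rings is cut, giving the phenol 11 and the acyl chloride 15. It is the only bond joining the rings, and cutting it gives two halves of similar size that are made independently. The forward step must acylate the C4 hydroxyl of 11 and spare the C6 hydroxyl. It relies on the hydrogen bond from the C6 hydroxyl to the ester carbonyl, which lowers its acidity and nucleophilicity, and on the bulk of the acyl group. Acylation at the stage of 10, where only one hydroxyl is free, was set aside because no later reagent could open the acetonide without also cleaving the new aryl ester.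

15 to 14, 13 and 12. These are functional-group changes only: the C–Cl bond, the methyl–oxygen ester bond and the two benzyl–oxygen ether bonds. Ring A is thus bought complete with its substitution pattern. The forward steps need exhaustive O-benzylation, including the chelated hydroxyl, and hydrolysis of an ester flanked by two ortho substituents, which needs forcing but harmless conditions.

11 to 10. The benzyl ester C–O bond is cut and the carboxyl carbon is tied back to the C6 oxygen through a dimethyl ketal. The reason is that 10 is what the ring-forming step delivers, and its acetonide is converted directly into the ester needed for the endgame, so no free acid of ring B is handled. The forward step is a transesterification by benzyloxide with loss of the ketal carbon as a ketone. It must overcome deactivation of the carbonyl by the para phenoxide.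

10 to 8. This is the strategic cut. The bond between C1 and C2 of ring B (C4a–C5 in 10) is broken and the arene is unfolded into the open-chain diketone 8, with 9 as the intermediate aldol. The alternating oxygen pattern of ring B maps onto a 1,3,5-tricarbonyl chain, so one operation gives the ring and fixes all four substituent positions from the chain order, with no aromatic substitution. The forward step must cyclise through carbon (C5 of the heterocycle) onto the terminal ketone and then dehydrate. It must not close through oxygen or onto the nearer ketone.

8 to 4 and 6. The bond between the heptyl ketone carbon and the neighbouring methylene is cut. This separates an eight-carbon acyl donor from a three-carbon-extended heterocycle. The forward step needs the terminal methyl of 4 to be the nucleophile, which is arranged by double deprotonation to 7, whose last-formed carbanion sits at the methyl terminus. The donor must deliver one acyl group to carbon and stop, which is why 6 is used and not 5 directly.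

4 to 1 and 2, and 6 to 5. Compound 4 is cut between its ketone carbon and the ring-attached methylene, through the extended enolate 3. Compound 6 is cut at the amide C–N bond. Compounds 1, 2 and 5 are commercial. The forward acylation must occur at the γ-carbon of the enolate, and because 4 is more acidic than 1 the enolate is used in excess.

## Other disconnections considered

Alternative 1: The cut removes both carbon substituents of ring B at once, the C2–heptyl bond and the C1–carboxyl bond, and leaves an aryne between C1 and C2.
- **Forward key step.** An excess of heptylmagnesium bromide A3 would exchange the iodine of 3,5-bis(benzyloxy)-2-iodophenyl trifluoromethanesulfonate A2 for magnesium, and the arylmagnesium would expel triflate. A further equivalent of A3 would add to the aryne at the carbon remote from the flanking benzyloxy group (the future C2). Carboxylation of the resulting C1 arylmagnesium would give 4,6-bis(benzyloxy)-2-heptylbenzoic acid A1. No ring is closed.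
- **In its favour.** Two adjacent carbon–carbon bonds would be made in one flask. The regiochemistry is steered by the inductive effect of the ortho oxygen, as is usual for 3-alkoxyarynes. No polycarbonyl intermediate is handled.
- **Against it here.** A2 is itself a multistep target, needing regioselective iodination and triflation of a 3,5-dialkoxyphenol in which three ring positions are activated. More seriously, A1 carries the same benzyl group on both ring B oxygens, whereas the depside needs the C4 oxygen free and the C6 oxygen masked. Both ethers would have to be removed and the carboxyl re-esterified to reach 11, passing through a free acid of ring B that decarboxylates easily.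
- **Comparison.** On control of the C1/C2 relationship the two plans are equal, since both are substrate-controlled. The alternative is better in that arylmagnesium carboxylation is robust and no enolisable tricarbonyl compound is involved. The chosen plan is better on structure, because the difference between the two oxygens comes free with ring construction. It is also shorter to 11: about six operations by the aryne route against five steps (four in line).

Alternative 2: Ring A is numbered from the carbonyl-bearing carbon C1′ to the methyl-bearing carbon C2′ and on to the hydroxylated carbons C4′ and C6′. The cut goes through ring A at C1′–C6′ and C2′–C3′, so C1′ and C2′ come from the triple bond of a but-2-ynoate and C3′ to C6′ from an electron-rich diene.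
- **Forward key step.** Compound 11 would be esterified on its C4 oxygen with a but-2-ynoyl group to benzyl 4-(but-2-ynoyloxy)-2-heptyl-6-hydroxybenzoate A5. A [4+2] cycloaddition of A5 with 1-methoxy-1,3-bis(trimethylsilyloxy)buta-1,3-diene A6 would join the methylene terminus of the diene to the methyl-bearing alkyne carbon and the ketene acetal carbon to the ester-bearing one. Loss of the methoxy group and of the silyl groups would close ring A as the free resorcinol in benzyl 4-[(2,4-dihydroxy-6-methylbenzoyl)oxy]-2-heptyl-6-hydroxybenzoate A4. Hydrogenolysis of the single benzyl ester of A4 would give 17.
- **In its favour.** Ring A never needs protecting groups. The hindered aroyl transfer of step 8 is replaced by acylation with a small linear acyl group. Steps 6 and 7 disappear.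
- **Against it here.** A β-methyl ynoate is a sluggish dienophile that needs heat, while A6 is thermally and hydrolytically delicate. A5 is an aryl ester and therefore an acylating agent, so the nucleophilic diene may attack its carbonyl and release 11, or add in a Mukaiyama–Michael sense without closing the ring. The free C6 hydroxyl of A5 would consume diene by silyl transfer.
- **Comparison.** The regiochemistry of the cycloaddition is electronically matched and in principle as secure as the chain-order control of step 4, so the plans are equal on that point. On step count the alternative is better by one step if A6 is bought, and not better if A6 must be made. It shares compounds 1 to 11 with the chosen plan, so it replaces the endgame and not the ring B strategy. On mechanism the chosen plan is better, because an acyl chloride esterification has fewer competing pathways than a thermal cycloaddition–aromatisation cascade on an activated ester.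

Alternative 3: The cut is made on both sides of the depside carbonyl carbon, at the C1′–carbonyl bond and the carbonyl–oxygen bond. The carbonyl carbon is supplied by carbon monoxide A9.
- **Forward key step.** 1,5-Bis(benzyloxy)-2-iodo-3-methylbenzene A8, A9 and 11 would combine under a palladium catalyst carrying a wide-bite-angle bisphosphine, with a tertiary amine base. Zerovalent palladium adds oxidatively into the C–I bond, A9 inserts into the aryl–palladium bond of the divalent palladium intermediate, and the aroyl group is transferred to the C4 phenoxide of 11. The product is benzyl 4-{[2,4-bis(benzyloxy)-6-methylbenzoyl]oxy}-2-heptyl-6-hydroxybenzoate A7, which is the same compound as 16. No ring is closed.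
- **In its favour.** A8 should be available in two steps from a 3,5-dialkoxytoluene-type precursor. The hindered saponification of step 7 and the acid chloride are avoided. Two bonds form in one operation, and the route rejoins the chosen plan at 16.
- **Against it here.** Capture of an aroyl–palladium species with two ortho substituents by a phenol, a weak nucleophile, is slow. Hydrodehalogenation and direct aryl ether formation can compete. Compound 11 still offers two hydroxyls, so the regiochemical question of step 8 remains. A toxic gas has to be handled.
- **Comparison.** Step count is equal (three operations for ring A in either plan), and convergence is equal. The alternative is better in avoiding a forcing ester hydrolysis and a stoichiometric activating agent. The chosen plan is better on mechanism, because its acylation is a simple addition–elimination with more predictable failure modes.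

Key step: step 4

Remark on the chemistry: the target has no stereocentre. The one stereocentre that appears on the way (the carbinol carbon of 9) forms as a racemate and is destroyed in the same flask, so all SMILES are written without stereodescriptors.

## Route

Step 1
Reactants: 1 2,2,6-trimethyl-4H-1,3-dioxin-4-one; 2 acetyl chloride
Product: 4 2,2-dimethyl-6-(2-oxopropyl)-4H-1,3-dioxin-4-one, via lithium dienolate 3 (not isolated)
Conditions: LiN(SiMe3)2 (1.0 equiv), THF, −78 °C; 2 (0.5 equiv), −78 °C; 1 M HCl
Reagents that add atoms: none
Why: LiN(SiMe3)2 removes a γ-proton of the vinylogous ester to give the extended enolate 3, which is C-acylated at its exocyclic carbon by the acid chloride (vinylogous Claisen-type acylation). Two equivalents of 3 per acid chloride are used because 4 is more acidic than 1 and is deprotonated by 3 as it forms.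

Step 2
Reactants: 5 octanoyl chloride
Product: 6 N-methoxy-N-methyloctanamide
Conditions: MeNHOMe·HCl, Et3N, CH2Cl2, 0 °C to rt
Reagents that add atoms: N,O-dimethylhydroxylamine hydrochloride, CNOC.Cl
Why: N-acylation of the hydroxylamine by the acid chloride (Schotten–Baumann-type amide formation) is fast and clean. The N-methoxy-N-methylamide (Weinreb amide) is made because it transfers exactly one acyl group to a carbanion, which the acid chloride would not do reliably with a dianion.

Step 3
Reactants: 4 2,2-dimethyl-6-(2-oxopropyl)-4H-1,3-dioxin-4-one; 6 N-methoxy-N-methyloctanamide
Product: 8 6-(2,4-dioxoundecyl)-2,2-dimethyl-4H-1,3-dioxin-4-one, via dilithium bis-enolate 7 (not isolated)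
Conditions: LiN(iPr)2 (2.2 equiv), THF, −78 °C; 6, −78 to −20 °C; 1 M HCl to pH 3
Reagents that add atoms: none
Why: The first equivalent of amide base removes the proton between ketone and dioxinone and the second the terminal methyl proton, giving 7, which reacts at its last-formed and most nucleophilic terminal carbon (Claisen-type acylation of a 1,3-dicarbonyl dianion). Acyl transfer from the N-methoxy-N-methylamide stops at the ketone level, so neither double acylation nor O-acylation is expected, and the cold acidic quench keeps 8 from cyclising early.

Step 4
Reactants: 8 6-(2,4-dioxoundecyl)-2,2-dimethyl-4H-1,3-dioxin-4-one
Product: 10 5-heptyl-7-hydroxy-2,2-dimethyl-4H-benzo[d][1,3]dioxin-4-one, via aldol adduct 9 (not isolated)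
Conditions: Et3N (2 equiv), CH2Cl2, rt; 1 M HCl wash
Reagents that add atoms: none
Why: Triethylamine removes a proton from the methylene flanked by the dioxinone and the first ketone, and the extended enolate reacts through dioxinone C5, its α-carbon, with the heptyl ketone carbonyl to give aldol adduct 9, which forms the bond between the future C1 and C2 and closes ring B. The closure is a 6-(enolexo)-exo-trig aldol, since the enolate double bond from dioxinone C5 to C4 and the attacked carbonyl both lie outside the new six-membered carbocycle. E1cB loss of water from 9 and tautomerisation of the remaining ring ketone to the phenol then give the arene, so the sequence is the established amine-mediated aldol condensation–aromatisation of diketo-dioxinones to resorcylate benzodioxinones and mirrors the aldol folding of a tetraketide. No stereocentre survives, because the carbinol carbon of 9 forms without control and is erased by dehydration. The step needs carbon cyclisation onto the terminal ketone only, and the substrate secures this in three ways. First, dioxinone C5 and the chain are both attached to dioxinone C6, so C5 reaches the heptyl ketone through a six-membered ring, whereas attack on the nearer ketone would need a four-membered ring. Second, the heterocycle holds the masked carboxyl carbon trans to the chain across the ring double bond, so neither a Claisen closure onto that carbon (leading to an acylphloroglucinol) nor attack of an enol oxygen on it (leading to a pyranone) is geometrically possible. Third, the acetonide keeps the carboxyl from decarboxylating and delivers 10 with the C7 hydroxyl (C4 of ring B) as its only free phenol.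

Step 5
Reactants: 10 5-heptyl-7-hydroxy-2,2-dimethyl-4H-benzo[d][1,3]dioxin-4-one
Product: 11 benzyl 2-heptyl-4,6-dihydroxybenzoate
Conditions: BnOH (5 equiv), NaH (2.5 equiv), THF, 0 to 60 °C; 1 M HCl
Reagents that add atoms: benzyl alcohol, OCc1ccccc1
Why: Sodium benzyloxide adds to the benzodioxinone carbonyl and the ring opens with loss of acetone (transesterification of an acylal-type ester), giving the benzyl ester and freeing the C6 oxygen in one operation. The C7 phenoxide of 10 slows the addition, hence the excess alkoxide and the warming, and the product is shielded from further attack as its bis-phenoxide.

Step 6
Reactants: 12 methyl orsellinate (methyl 2,4-dihydroxy-6-methylbenzoate)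
Product: 13 methyl 2,4-bis(benzyloxy)-6-methylbenzoate
Conditions: BnBr (2.5 equiv), K2CO3, DMF, 60 °C
Reagents that add atoms: benzyl bromide, BrCc1ccccc1
Why: Williamson etherification; the non-chelated C4 hydroxyl reacts first and the hydrogen-bonded C2 hydroxyl follows in warm DMF with excess bromide.

Step 7
Reactants: 13 methyl 2,4-bis(benzyloxy)-6-methylbenzoate
Product: 14 2,4-bis(benzyloxy)-6-methylbenzoic acid
Conditions: KOH, DMSO–H2O (4:1), 90 °C; 1 M HCl, 0 °C
Reagents that add atoms: potassium hydroxide, [K+].[OH-]
Why: Saponification of a methyl ester shielded by two ortho substituents needs hot KOH in aqueous DMSO, to which benzyl aryl ethers are inert. Cold acidification should give 14 without decarboxylation because its ortho and para oxygens are etherified.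

Step 8
Reactants: 14 2,4-bis(benzyloxy)-6-methylbenzoic acid; 11 benzyl 2-heptyl-4,6-dihydroxybenzoate
Product: 16 benzyl 4-{[2,4-bis(benzyloxy)-6-methylbenzoyl]oxy}-2-heptyl-6-hydroxybenzoate, via acid chloride 15 (not isolated)
Conditions: (COCl)2, DMF (cat.), CH2Cl2, 0 °C to rt, evaporate; 11 (1.0 equiv), Et3N, DMAP (cat.), CH2Cl2, 0 °C to rt
Reagents that add atoms: none
Why: Oxalyl chloride with catalytic DMF converts 14 into 15, which acylates 11 by DMAP-catalysed addition–elimination (esterification of a phenol by an acyl chloride). The C4 hydroxyl reacts because it is the more acidic and the unencumbered one, whereas the C6 hydroxyl is held in a hydrogen bond to the benzyl ester carbonyl. One equivalent of the bulky chloride keeps double acylation down.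

Step 9
Reactants: 16 benzyl 4-{[2,4-bis(benzyloxy)-6-methylbenzoyl]oxy}-2-heptyl-6-hydroxybenzoate
Product: 17 4-[(2,4-dihydroxy-6-methylbenzoyl)oxy]-2-heptyl-6-hydroxybenzoic acid
Conditions: H2 (1 atm), 10% Pd/C, EtOAc, rt
Reagents that add atoms: none
Why: Hydrogenolysis over palladium cleaves the benzyl ester and both benzyl ethers as toluene under neutral conditions at room temperature. This leaves the aryl ester between the rings and the acid of ring B untouched, and no stereocentre is involved.

## Compound list

1 | 2,2,6-trimethyl-4H-1,3-dioxin-4-one | CC1=CC(=O)OC(C)(C)O1 | starting material
2 | acetyl chloride | CC(Cl)=O | starting material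
3 | lithium 2,2-dimethyl-6-methylidene-6H-1,3-dioxin-4-olate (lithium dienolate of 1, not isolated) | C=C1C=C(O[Li])OC(C)(C)O1 | intermediate
4 | 2,2-dimethyl-6-(2-oxopropyl)-4H-1,3-dioxin-4-one | CC(=O)CC1=CC(=O)OC(C)(C)O1 | intermediate
5 | octanoyl chloride | CCCCCCCC(Cl)=O | starting material
6 | N-methoxy-N-methyloctanamide | CCCCCCCC(=O)N(C)OC | intermediate
7 | dilithium bis-enolate of 4 (terminal enolate plus dioxinone dienolate, not isolated) | C=C(O[Li])C=C1C=C(O[Li])OC(C)(C)O1 | intermediate
8 | 6-(2,4-dioxoundecyl)-2,2-dimethyl-4H-1,3-dioxin-4-one | CCCCCCCC(=O)CC(=O)CC1=CC(=O)OC(C)(C)O1 | intermediate
9 | 5-heptyl-5-hydroxy-2,2-dimethyl-5,6-dihydro-4H-1,3-benzodioxine-4,7(8H)-dione (racemic aldol adduct, not isolated) | CCCCCCCC1(O)CC(=O)CC2=C1C(=O)OC(C)(C)O2 | intermediate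
10 | 5-heptyl-7-hydroxy-2,2-dimethyl-4H-benzo[d][1,3]dioxin-4-one | CCCCCCCc1cc(O)cc2OC(C)(C)OC(=O)c12 | intermediate
11 | benzyl 2-heptyl-4,6-dihydroxybenzoate | CCCCCCCc1cc(O)cc(O)c1C(=O)OCc1ccccc1 | intermediate
12 | methyl orsellinate (methyl 2,4-dihydroxy-6-methylbenzoate) | COC(=O)c1c(C)cc(O)cc1O | starting material
13 | methyl 2,4-bis(benzyloxy)-6-methylbenzoate | COC(=O)c1c(C)cc(OCc2ccccc2)cc1OCc1ccccc1 | intermediate
14 | 2,4-bis(benzyloxy)-6-methylbenzoic acid | OC(=O)c1c(C)cc(OCc2ccccc2)cc1OCc1ccccc1 | intermediate
15 | 2,4-bis(benzyloxy)-6-methylbenzoyl chloride (not isolated) | ClC(=O)c1c(C)cc(OCc2ccccc2)cc1OCc1ccccc1 | intermediate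
16 | benzyl 4-{[2,4-bis(benzyloxy)-6-methylbenzoyl]oxy}-2-heptyl-6-hydroxybenzoate | CCCCCCCc1cc(OC(=O)c2c(C)cc(OCc3ccccc3)cc2OCc2ccccc2)cc(O)c1C(=O)OCc1ccccc1 | intermediate
17 | 4-[(2,4-dihydroxy-6-methylbenzoyl)oxy]-2-heptyl-6-hydroxybenzoic acid | CCCCCCCc1cc(OC(=O)c2c(C)cc(O)cc2O)cc(O)c1C(=O)O | target

## Step count and least certain steps

Total step count: 9. Longest linear sequence: 6 steps (steps 1, 3, 4, 5, 8, 9, from compound 1). The ring A arm (steps 6 and 7) and the acyl donor (step 2) are side branches.

Step 4 (key step). The most likely failure is stalling at the aldol stage or slow dehydration, which gives the chain time to fragment by retro-Claisen cleavage or to be opened at the acetonide by adventitious nucleophiles. The fallback closes the ring on the open-chain ester instead of on the dioxinone. It sets out from 8, which would be heated in toluene at 110 °C with benzyl alcohol. Retro-[4+2] loss of acetone gives the acylketene 3,5,7-trioxotetradec-1-en-1-one F1, which is trapped as benzyl 3,5,7-trioxotetradecanoate F2. Treatment of F2 with Cs2CO3 and then 1 M HCl should effect the same aldol condensation and aromatisation and give 11 directly, where the route is rejoined. Lactonisation of the free ester to a pyranone can compete, which is why this is the fallback and not the main line.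

Step 3. The most likely failure is proton transfer from the α-position of the amide to the bis-enolate (enolisation instead of addition) or incomplete second deprotonation, both of which return 4. The fallback replaces acylation by aldol addition and oxidation. It sets out from 4. The bis-enolate 7 would be generated as in step 3 and added to octanal (CCCCCCCC=O) at −78 °C, giving the racemic aldol 6-(4-hydroxy-2-oxoundecyl)-2,2-dimethyl-4H-1,3-dioxin-4-one F3. Neutral oxidation of the β-hydroxy ketone with 2-iodoxybenzoic acid in EtOAc at 70 °C should then give 8, where the route is rejoined.

Step 5. The most likely failure is sluggish transesterification, because the C7 phenoxide donates into the carbonyl. Prolonged heating then invites debenzylation of the product ester by alkoxide and decarboxylation. The fallback separates ring opening from ester formation. It sets out from 10, which would be hydrolysed with aqueous KOH in DMSO at 60 °C and acidified cold to give 2-heptyl-4,6-dihydroxybenzoic acid F4. Carboxylate-selective alkylation with benzyl bromide and KHCO3 in DMF at rt should give 11, where the route is rejoined. F4 must be kept cold and used at once because it decarboxylates easily.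

Step 8. The most likely failure is slow acyl transfer from the hindered chloride, which leaves time for hydrolysis back to 14 or, under forcing, for acylation of the chelated C6 hydroxyl as well. The fallback changes the activation from base-mediated acyl chloride chemistry to an acid-mediated mixed anhydride. It sets out from 14 and 11. Acid 14 would be treated with trifluoroacetic anhydride in toluene at rt to give 2,4-bis(benzyloxy)-6-methylbenzoic trifluoroacetic anhydride F5. The two ortho substituents and the donor oxygens favour ionisation of F5 towards an acylium-type electrophile, which should acylate the non-chelated C4 hydroxyl of 11 while the C6 hydroxyl stays protonated and hydrogen-bonded. This gives 16, where the route is rejoined.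

## Further compounds

F1 | step 4 | 3,5,7-trioxotetradec-1-en-1-one (acylketene) | CCCCCCCC(=O)CC(=O)CC(=O)C=C=O
F2 | step 4 | benzyl 3,5,7-trioxotetradecanoate | CCCCCCCC(=O)CC(=O)CC(=O)CC(=O)OCc1ccccc1
F3 | step 3 | 6-(4-hydroxy-2-oxoundecyl)-2,2-dimethyl-4H-1,3-dioxin-4-one (racemic) | CCCCCCCC(O)CC(=O)CC1=CC(=O)OC(C)(C)O1
F4 | step 5 | 2-heptyl-4,6-dihydroxybenzoic acid | CCCCCCCc1cc(O)cc(O)c1C(=O)O
F5 | step 8 | 2,4-bis(benzyloxy)-6-methylbenzoic trifluoroacetic anhydride | Cc1cc(OCc2ccccc2)cc(OCc2ccccc2)c1C(=O)OC(=O)C(F)(F)F
A1 | alternative 1 | 4,6-bis(benzyloxy)-2-heptylbenzoic acid | CCCCCCCc1cc(OCc2ccccc2)cc(OCc2ccccc2)c1C(=O)O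
A2 | alternative 1 | 3,5-bis(benzyloxy)-2-iodophenyl trifluoromethanesulfonate | FC(F)(F)S(=O)(=O)Oc1cc(OCc2ccccc2)cc(OCc2ccccc2)c1I
A3 | alternative 1 | heptylmagnesium bromide | CCCCCCC[Mg]Br
A4 | alternative 2 | benzyl 4-[(2,4-dihydroxy-6-methylbenzoyl)oxy]-2-heptyl-6-hydroxybenzoate | CCCCCCCc1cc(OC(=O)c2c(C)cc(O)cc2O)cc(O)c1C(=O)OCc1ccccc1
A5 | alternative 2 | benzyl 4-(but-2-ynoyloxy)-2-heptyl-6-hydroxybenzoate | CCCCCCCc1cc(OC(=O)C#CC)cc(O)c1C(=O)OCc1ccccc1
A6 | alternative 2 | 1-methoxy-1,3-bis(trimethylsilyloxy)buta-1,3-diene | COC(O[Si](C)(C)C)=CC(=C)O[Si](C)(C)C
A7 | alternative 3 | benzyl 4-{[2,4-bis(benzyloxy)-6-methylbenzoyl]oxy}-2-heptyl-6-hydroxybenzoate (identical with 16) | CCCCCCCc1cc(OC(=O)c2c(C)cc(OCc3ccccc3)cc2OCc2ccccc2)cc(O)c1C(=O)OCc1ccccc1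
A8 | alternative 3 | 1,5-bis(benzyloxy)-2-iodo-3-methylbenzene | Cc1cc(OCc2ccccc2)cc(OCc2ccccc2)c1I
A9 | alternative 3 | carbon monoxide | [C-]#[O+]
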